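## Structural features

The target is a daucane: a cyclopentane (C1–C5) and a cycloheptane (C5–C10 plus C1) joined through the C1–C5 bond in a trans fusion, with a methyl group on the quaternary carbon C1 and H5 on the opposite face. Eight stereocentres lie on nine of the ten ring atoms. C1 stands between the carbinol carbons C2 (acetate) and C10 (free hydroxyl), and both oxygens are cis to the C1 methyl. C4 is a tertiary carbinol bearing the isopropyl group, with its oxygen also on the methyl face. The anisoate on C6 is equatorial and on the face opposite to the methyl, and the trisubstituted C8–C9 epoxide is on that same opposite face, anti to the neighbouring C10 hydroxyl. Fragile elements are the epoxy alcohol (acid, base), the two different esters next to free hydroxyls (acyl migration from O2 to O10), and the tertiary C4 hydroxyl, which is the aldol partner of any C6 ketone intermediate (retro-aldol, dehydration). The real difficulty is the quaternary C1 inside this oxygenation pattern and the need to place three oxygens of the seven-membered ring on different faces: O10 on the hindered methyl face, O6 and the epoxide on the other. The key step exploits that C5–C10 carry their substituents like a benzene ring: the oxygen on C6 is ortho and the methyl on C8 is para to C5. C1, bonded to carbonyl-level C2 and carrying its own methyl, is then the one carbon inserted into the C5–C10 bond of that arene.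

## Logic of the disconnections

24 to 23. The C8–O and C9–O bonds of the epoxide are cut. The epoxy alcohol is the most sensitive unit and is made last, so no deprotection follows it. The forward step must epoxidise anti to the free C10 hydroxyl, on the face away from the C1 methyl, so a non-directed oxidant is required; a metal-directed epoxidation would give the syn epoxide.

23 to 19 (through 22 and 20). The C10–H bond, the acyl C–O bond at O6 (to 21) and the C10 carbonyl are taken back to a C10 carbinol of opposite configuration. An epoxidation of C9=C10 from the open face puts O10 anti to the C1 methyl, which is the epimer of what 24 needs. An oxidation and reduction at C10 corrects this and, while C10 is a ketone, leaves O6 as the only hydroxyl that can be acylated. The forward steps need an oxidant that touches only the allylic alcohol and a hydride that attacks the C10 ketone anti to the C1 methyl.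

19 to 16 (through 18 and 17). The C6–H and C7–H bonds are removed, the C9–O bond is re-formed to give the epoxide of 17, and the epoxide oxygen is then removed. This traces O10 and the C8=C9 alkene to the C9=C10 alkene of a dienone, so that 16 has only the stereocentres C1, C2, C4 and C5. Forward, the oxidant must choose the γ,δ-alkene, and the C6 ketone must be reduced to the equatorial alcohol, whose hydrogen sits syn to the axial C1 methyl. This calls for an electron-transfer reduction and not a hydride.

16 to 13 (through 15 and 14). The two Si–O bonds are restored (C5 becomes sp2 again), the acetyl C–O bond is cut and C2 returns to a ketone. This leads to a compound with two stereocentres. Forward, the C2 hydride must come anti to the C1 methyl, and the proton must enter C5 on the face opposite to the methyl.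

13 to 11 (through 12). The bonds C1–C5 and C1–C10 are cut and C5–C10 is restored. Two rings and the quaternary centre are traced to a flat arene, and all fifteen skeletal carbons and the oxygens at C2, C4 and C6 are already present. The forward step must add to the unsubstituted ipso–ortho bond and to one arene face relative to C4. This is built into 11 by bridging O4 and O6 with one silicon atom, which fixes the rotamer about C4–C5. A check of C4 in 11 and of C1 and C4 in 13 against 24 shows the same spatial arrangement, so no stereodescriptor needs changing.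

11 to 7 (through 10, 9 and 8). The C1–C2 bond is cut to an acyl unit and the diazo carbon with its methyl, and the acid carbon C2 is traced to the internal carbon of a terminal alkene. The forward steps need an oxidative cleavage that spares the electron-rich arene and a neutral acid activation.

7 to 4 and 5 (through 6). The two Si–O bonds and the C3–C4 bond are cut. The only stereocentre that is not derived from another one is now set by adding an allyl group to a ketone. The free phenol of 4 is used as the handle that binds the chiral allyl donor 5, so no O-alkylation is needed.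

4 to 1 and 2 (through 3). The aryl–acyl bond C4–C5 is cut. The acyl group must end ortho to the oxygen and para to the methyl, which is the normal outcome of a high-temperature acyl shift from oxygen to carbon in this cresol.

## Other disconnections considered

Alternative 1: The cut removes C7 as a one-carbon insert between C6 and C8 and traces the bicycle to the hydrindenedione A1; the (7aR) antipode is the one that maps onto C1 of 24. Forward, the silyl dienol ether A2 would be cyclopropanated at its oxygen-bearing double bond (Et2Zn, CH2I2). FeCl3 (trivalent iron) would then cleave the internal bond of the siloxycyclopropane, and loss of HCl would give the cycloheptadienone A3.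
- In favour: the quaternary C1 comes enantiopure from an organocatalytic annulation, O2 is set cis to the methyl by a standard hydride reduction, no diazo compound is needed and the chemistry scales. On the security of C1 and C2 this plan is better than the chosen one, where C1 depends on the facial course of a carbene addition.
- Against: A3 holds eleven of the fifteen skeletal carbons. The C8 methyl, the isopropyl group with the tertiary C4 hydroxyl, the C6 and C10 oxygens and the trans fusion at C5 must all be added afterwards. C4 is a vinylic CH in A3 and must first be raised to a ketone.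
- Comparison: 13 already has every carbon and the oxygens at C2, C4 and C6. Both key steps are cyclopropane-opening ring expansions (oxidative and stepwise in one, pericyclic in the other) and look comparably reliable. In step economy alternative 1 is expected to be the longer route, because of the later C–C bond formations.

Alternative 2: The cut is C3–C4, made on a preformed seven-membered ring. Forward, Rh2(OAc)4 (divalent rhodium) would turn the diazoketone A4 into a carbenoid at C3 that inserts into the tertiary C4–H bond of the silylated carbinol side chain, closing the cyclopentanone of diketone A5.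
- In favour: 1,5-insertion into an oxygen-activated tertiary C–H bond is among the most dependable carbenoid reactions and goes with retention. The congested C4 carbinol is therefore made from a secondary silyl ether of known configuration, and the trans relation of C1 and C5 is fixed before the step instead of by a late protonation. On C4 and C5 it is the equal or the better of the chosen plan.
- Against: A4 already contains the quaternary C1 next to C5 and the side-chain centre, so the hard part is only moved into the synthesis of a trisubstituted cycloheptenone. The carbenoid could also attack the C6 carbonyl oxygen or the C7=C8 alkene. A5 has C9 and C10 as plain methylene groups, so a dehydrogenation is needed before the C10 hydroxyl and the epoxide can be introduced.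
- Comparison: A5 and 16 are at a similar level, but 16 has the C9=C10 alkene that leads to O10. The C–H insertion is at least as reliable as the arene cycloaddition. The chosen plan is shorter because the arene supplies the seven-membered ring with its unsaturation, whereas alternative 2 must first build that ring.

Alternative 3: The cut is C1–C10. Forward, Cp2TiCl (trivalent titanium) would open the C1–C2 epoxide of A6 by electron transfer to the tertiary C1 radical. This radical adds to C10, the alkoxy-bearing end of the tethered dienone, and the titanium dienolate is protonated at C7 to give A7.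
- In favour: A7 is the most advanced key-step product of the four plans. O2, O4, the C6 ketone, the C8=C9 alkene and O10 are all in place, and O2 is cis to the C1 methyl. No redox correction at C10 would be needed if the addition sets C10 as drawn. On endgame length and on the C10 oxygen it is better than the chosen plan.
- Against: a tertiary radical must form a quaternary centre in a seven-membered ring closure onto a carbon that carries an alkoxy group, which makes that terminus electron-rich and a poor radical acceptor. The tertiary radical can instead lose hydrogen to give an allylic alcohol or be reduced. Two stereocentres (C1 and C10) are set at once without an obvious control element. A6 needs a fully substituted cyclopentane epoxide and a Z-configured dienone.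
- Comparison: A7 is closer to 24 than 13 is. The radical step is the least secure of the four key steps, while the arene cycloaddition rests on a close precedent class. What is saved after the key step is likely spent, and more, before it.

Key step: step 6

Remarks on the chemistry:
- Bicyclic compounds are named on the daucane skeleton (fusion atoms C1 and C5, five-membered ring C1–C5, seven-membered ring C5–C10 and C1, methyl groups on C1 and C8, isopropyl on C4); β is the face of the C1 methyl, α the opposite face.
- Assumption: the (S,S)-silane 5 is taken to deliver the allyl group to the face of 4 that gives the (R)-carbinol; if the first run gives the antipode, the (R,R)-silane is used and nothing else changes.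

## Route

Step 1
Reactants: 1 3-methylphenol (m-cresol); 2 2-methylpropanoyl chloride (isobutyryl chloride)
Product: 4 1-(2-hydroxy-4-methylphenyl)-2-methylpropan-1-one, via 3-methylphenyl 2-methylpropanoate 3 (not isolated)
Conditions: neat, 23 → 80 °C; then AlCl3 (1.5 equiv), 140 °C; then aq. HCl
Reagents that add atoms: none
Why: O-acylation followed by a Fries rearrangement; at high temperature the chelated ortho-hydroxy ketone is favoured, and of the two ortho positions the one para to the methyl group is open while the one between OH and CH3 is hindered.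

Step 2
Reactants: 4 1-(2-hydroxy-4-methylphenyl)-2-methylpropan-1-one; 5 (3aS,7aS)-2-allyl-1,3-bis(4-bromobenzyl)-2-chlorooctahydro-1H-1,3,2-benzodiazasilole
Product: 6 2-[(3R)-3-hydroxy-2-methylhex-5-en-3-yl]-5-methylphenol
Conditions: CH2Cl2, 23 → 40 °C; then 1 M HCl, EtOAc, 0 °C
Reagents that add atoms: none
Why: Phenol-directed asymmetric allylation: the phenol displaces chloride on the strained, Lewis-acidic silicon and the bound ketone is allylated intramolecularly through a closed six-membered transition state inside the chiral diamine; this reaction class is established for hindered 2-hydroxyaryl alkyl ketones. It sets C4 as R.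

Step 3
Reactants: 6 2-[(3R)-3-hydroxy-2-methylhex-5-en-3-yl]-5-methylphenol
Product: 7 (4R)-2,2-di-tert-butyl-7-methyl-4-(propan-2-yl)-4-(prop-2-en-1-yl)-4H-1,3,2-benzodioxasiline
Conditions: tBu2Si(OTf)2, 2,6-lutidine, CH2Cl2, 0 → 23 °C
Reagents that add atoms: di-tert-butylsilyl bis(trifluoromethanesulfonate) CC(C)(C)[Si](OS(=O)(=O)C(F)(F)F)(OS(=O)(=O)C(F)(F)F)C(C)(C)C
Why: Silylene protection of a 1,3-related phenol and tertiary alcohol under basic conditions, which avoids the acid that would ionise the benzylic carbinol. The six-membered ring is the conformational lock used in step 6.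

Step 4
Reactants: 7 (4R)-2,2-di-tert-butyl-7-methyl-4-(propan-2-yl)-4-(prop-2-en-1-yl)-4H-1,3,2-benzodioxasiline
Product: 9 [(4R)-2,2-di-tert-butyl-7-methyl-4-(propan-2-yl)-4H-1,3,2-benzodioxasilin-4-yl]acetic acid, via aldehyde 8 (not isolated)
Conditions: O3, CH2Cl2, −78 °C; PPh3; then NaClO2, NaH2PO4, 2-methylbut-2-ene, tBuOH/H2O, 23 °C
Reagents that add atoms: ozone [O-][O+]=O; sodium chlorite [Na+].[O-]Cl=O
Why: Ozonolysis of the terminal alkene, which reacts far faster than the arene, with reductive work-up, then Pinnick oxidation of the crude aldehyde at buffered pH; the silylene and C4 are not touched.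

Step 5
Reactants: 9 [(4R)-2,2-di-tert-butyl-7-methyl-4-(propan-2-yl)-4H-1,3,2-benzodioxasilin-4-yl]acetic acid
Product: 11 3-diazo-1-[(4R)-2,2-di-tert-butyl-7-methyl-4-(propan-2-yl)-4H-1,3,2-benzodioxasilin-4-yl]butan-2-one, via acid chloride 10 (not isolated)
Conditions: Me2C=C(Cl)NMe2, CH2Cl2, 0 → 23 °C; then CH3CHN2 (3 equiv, from N-ethyl-N-nitrosourea, KOH), Et2O, −20 → 0 °C
Reagents that add atoms: diazoethane CC=[N+]=[N-]; 1-chloro-N,N,2-trimethylprop-1-en-1-amine CC(C)=C(Cl)N(C)C (chlorine of 10 only)
Why: The α-chloroenamine makes the acid chloride without free HCl, and acylation of diazoethane (excess takes up the HCl) is the standard Arndt–Eistert-type route to terminally methylated diazoketones.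

Step 6
Reactants: 11 3-diazo-1-[(4R)-2,2-di-tert-butyl-7-methyl-4-(propan-2-yl)-4H-1,3,2-benzodioxasilin-4-yl]butan-2-one
Product: 13 (1R,4R)-4,6-O-(di-tert-butylsilanediyl)-4,6-dihydroxydauca-5,7,9-trien-2-one, via norcaradiene 12 (not isolated)
Conditions: Cu(MeCN)4PF6 (5 mol %), 2,2'-(propane-2,2-diyl)bis[(4S)-4-tert-butyl-4,5-dihydro-1,3-oxazole] (6 mol %), CH2Cl2, 40 °C, slow addition of 11
Reagents that add atoms: none
Why: The copper carbene formed from 11 with loss of N2 adds to the C5–C10 bond of the arene in an intramolecular [2+1] cycloaddition, and the norcaradiene 12 opens by a thermal disrotatory six-electron electrocyclic reaction that breaks C5–C10; the closest known reaction type is the intramolecular Buchner reaction of 2-diazo-5-arylpentan-3-ones to 8a-methylazulenones with Cu(MeCN)4PF6 and a bis(oxazoline) or with Rh2(OAc)4. The five-membered ring closes when C1 bonds to the ipso carbon C5 across the three-atom tether C2–C3–C4, and the seven-membered ring is formed by ring expansion of the six-membered ring when the cyclopropane bond opens, not by a cyclisation. The one new stereocentre, C1, is controlled by C4 through the silylene ring: the ring holds the C4–O bond near the arene plane on the side of C6, so C3 stands on one face of the arene and the isopropyl group on the other. The carbene can therefore reach only the C5–C10 bond and only from the face of C3, which places the C1 methyl cis to O4 as in 24. The same lock secures the regioselectivity, because the oxygen-bearing C5–C6 bond is out of reach of the tether. Chemoselectivity is needed against insertion into the isopropyl methine C–H bond, ylide formation at O4 and 1,2-hydride shift to an enone; copper carbenes insert poorly into C–H bonds, O4 is tied to a bulky silicon and points away from C1, and α-methyl diazoketones of this class are known to cyclise. The ligand tempers the carbene and is not relied on for facial control.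

Step 7
Reactants: 13 (1R,4R)-4,6-O-(di-tert-butylsilanediyl)-4,6-dihydroxydauca-5,7,9-trien-2-one
Product: 14 (1R,2R,4R)-4,6-O-(di-tert-butylsilanediyl)dauca-5,7,9-triene-2,4,6-triol
Conditions: (S)-1-methyl-3,3-diphenyltetrahydro-1H,3H-pyrrolo[1,2-c][1,3,2]oxazaborole (0.3 equiv), catecholborane, toluene, −78 → −20 °C
Reagents that add atoms: none
Why: Oxazaborolidine-catalysed (CBS) reduction with the quaternary C1 as the large and C3H2 as the small flank; the S catalyst is the one predicted to give the 2R alcohol. This agrees with the substrate bias for hydride attack anti to the pseudo-axial C1 methyl, so O2 ends cis to the methyl; catecholborane at low temperature leaves the triene alone.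

Step 8
Reactants: 14 (1R,2R,4R)-4,6-O-(di-tert-butylsilanediyl)dauca-5,7,9-triene-2,4,6-triol
Product: 15 (1R,2R,4R)-4,6-O-(di-tert-butylsilanediyl)-4,6-dihydroxydauca-5,7,9-trien-2-yl acetate
Conditions: Ac2O, Et3N, 4-dimethylaminopyridine (cat.), CH2Cl2, 23 °C
Reagents that add atoms: acetic anhydride CC(=O)OC(C)=O
Why: Nucleophile-catalysed acetylation of the only free hydroxyl; the acetate is placed now because later O2 could not be told apart from O10.

Step 9
Reactants: 15 (1R,2R,4R)-4,6-O-(di-tert-butylsilanediyl)-4,6-dihydroxydauca-5,7,9-trien-2-yl acetate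
Product: 16 (1R,2R,4R,5R)-4-hydroxy-6-oxodauca-7,9-dien-2-yl acetate
Conditions: HF·pyridine, pyridine, THF, 0 → 23 °C
Reagents that add atoms: none
Why: Fluoride cleaves both Si–O bonds, and the trienol ketonises by protonation at C5, the only carbon whose cation is stabilised by O6. The proton should enter anti to the pseudo-axial C1 methyl to give the trans fusion; this isomer should also be the more stable one (C6 anti to the isopropyl group, hydrogen bond from the C4 hydroxyl to the C6 carbonyl) and can be reached by enolisation.

Step 10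
Reactants: 16 (1R,2R,4R,5R)-4-hydroxy-6-oxodauca-7,9-dien-2-yl acetate
Product: 17 (1R,2R,4R,5R,9R,10S)-9,10-epoxy-4-hydroxy-6-oxodauc-7-en-2-yl acetate (epoxide on the α face)
Conditions: dimethyldioxirane, acetone, 0 °C
Reagents that add atoms: dimethyldioxirane CC1(C)OO1
Why: Electrophilic epoxidation takes the γ,δ-alkene C9=C10, which is more electron-rich than the α,β-alkene of the dienone, and comes from the face anti to the axial C1 methyl; the neutral oxidant spares the aldol unit.

Step 11
Reactants: 17 (1R,2R,4R,5R,9R,10S)-9,10-epoxy-4-hydroxy-6-oxodauc-7-en-2-yl acetate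
Product: 19 (1S,2R,4R,5S,6S,10R)-4,6,10-trihydroxydauc-8-en-2-yl acetate (6α-OH and 10α-OH), via hydroxy enone 18 (not isolated)
Conditions: SmI2 (2.2 equiv), MeOH, THF, −78 °C; then SmI2 (3 equiv), −78 → 0 °C
Reagents that add atoms: none
Why: Two-electron reduction of the vinylogous α-oxy ketone by divalent samarium breaks the C9–O bond, and protonation of the dienolate at C7 leaves the C8=C9 alkene with O10 retained. The additional reagent then reduces the β-hydroxy ketone through a chelate with the free C4 hydroxyl; protonation of the α-oxy organosamarium should give the more stable equatorial 6α-alcohol, anti to O4, in line with the known anti preference of this reagent with β-hydroxy ketones.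

Step 12
Reactants: 19 (1S,2R,4R,5S,6S,10R)-4,6,10-trihydroxydauc-8-en-2-yl acetate
Product: 20 (1R,2R,4R,5S,6S)-4,6-dihydroxy-10-oxodauc-8-en-2-yl acetate
Conditions: MnO2 (excess), CH2Cl2, 23 °C
Reagents that add atoms: none
Why: MnO2 oxidises only the allylic C10 alcohol; this removes the wrongly configured C10 centre and leaves O6 as the only acylable hydroxyl.

Step 13
Reactants: 20 (1R,2R,4R,5S,6S)-4,6-dihydroxy-10-oxodauc-8-en-2-yl acetate; 21 4-methoxybenzoyl chloride
Product: 22 (1R,2R,4R,5S,6S)-2-acetoxy-4-hydroxy-10-oxodauc-8-en-6-yl 4-methoxybenzoate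
Conditions: pyridine, 4-dimethylaminopyridine (cat.), CH2Cl2, 0 → 23 °C
Reagents that add atoms: none
Why: Acylation of the equatorial secondary C6 hydroxyl; the hindered tertiary C4 hydroxyl does not react, and the weak base avoids γ-deprotonation of the enone.

Step 14
Reactants: 22 (1R,2R,4R,5S,6S)-2-acetoxy-4-hydroxy-10-oxodauc-8-en-6-yl 4-methoxybenzoate
Product: 23 (1S,2R,4R,5S,6S,10S)-2-acetoxy-4,10-dihydroxydauc-8-en-6-yl 4-methoxybenzoate (10β-OH)
Conditions: NaBH4, CeCl3·7H2O, MeOH, −78 °C
Reagents that add atoms: none
Why: Luche 1,2-reduction; hydride attacks the C10 carbonyl axially from the α face, anti to the axial methyl on the adjacent C1, as in ketones next to an angular methyl, so O10 ends equatorial and cis to the methyl. Both esters survive these conditions.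

Step 15
Reactants: 23 (1S,2R,4R,5S,6S,10S)-2-acetoxy-4,10-dihydroxydauc-8-en-6-yl 4-methoxybenzoate
Product: 24 (1S,2R,4R,5S,6S,8R,9S,10R)-2-acetoxy-8,9-epoxy-4,10-dihydroxydaucan-6-yl 4-methoxybenzoate (target)
Conditions: dimethyldioxirane, acetone/MeOH, 0 °C
Reagents that add atoms: dimethyldioxirane CC1(C)OO1
Why: Dioxirane epoxidation of the trisubstituted alkene from the α face, because the β face is shielded by the syn-axial C1 methyl and the protic co-solvent weakens delivery by the C10 hydroxyl. The neutral conditions keep the epoxy alcohol and both esters intact.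

## Compound list

1 | 3-methylphenol (m-cresol) | Cc1cccc(O)c1 | starting material
2 | 2-methylpropanoyl chloride (isobutyryl chloride) | CC(C)C(Cl)=O | starting material
3 | 3-methylphenyl 2-methylpropanoate | CC(C)C(=O)Oc1cccc(C)c1 | intermediate
4 | 1-(2-hydroxy-4-methylphenyl)-2-methylpropan-1-one | CC(C)C(=O)c1ccc(C)cc1O | intermediate
5 | (3aS,7aS)-2-allyl-1,3-bis(4-bromobenzyl)-2-chlorooctahydro-1H-1,3,2-benzodiazasilole | C=CC[Si]1(Cl)N(Cc2ccc(Br)cc2)[C@H]2CCCC[C@@H]2N1Cc1ccc(Br)cc1 | starting material
6 | 2-[(3R)-3-hydroxy-2-methylhex-5-en-3-yl]-5-methylphenol | C=CC[C@@](O)(C(C)C)c1ccc(C)cc1O | intermediate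
7 | (4R)-2,2-di-tert-butyl-7-methyl-4-(propan-2-yl)-4-(prop-2-en-1-yl)-4H-1,3,2-benzodioxasiline | C=CC[C@]1(C(C)C)O[Si](C(C)(C)C)(C(C)(C)C)Oc2cc(C)ccc21 | intermediate
8 | [(4R)-2,2-di-tert-butyl-7-methyl-4-(propan-2-yl)-4H-1,3,2-benzodioxasilin-4-yl]acetaldehyde | O=CC[C@]1(C(C)C)O[Si](C(C)(C)C)(C(C)(C)C)Oc2cc(C)ccc21 | intermediate
9 | [(4R)-2,2-di-tert-butyl-7-methyl-4-(propan-2-yl)-4H-1,3,2-benzodioxasilin-4-yl]acetic acid | OC(=O)C[C@]1(C(C)C)O[Si](C(C)(C)C)(C(C)(C)C)Oc2cc(C)ccc21 | intermediate
10 | [(4R)-2,2-di-tert-butyl-7-methyl-4-(propan-2-yl)-4H-1,3,2-benzodioxasilin-4-yl]acetyl chloride | ClC(=O)C[C@]1(C(C)C)O[Si](C(C)(C)C)(C(C)(C)C)Oc2cc(C)ccc21 | intermediate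
11 | 3-diazo-1-[(4R)-2,2-di-tert-butyl-7-methyl-4-(propan-2-yl)-4H-1,3,2-benzodioxasilin-4-yl]butan-2-one (the 2-diazo-5-aryl-6-methyl-5-silyloxyheptan-3-one with O4 and the aryl oxygen bridged by tBu2Si) | CC(=[N+]=[N-])C(=O)C[C@]1(C(C)C)O[Si](C(C)(C)C)(C(C)(C)C)Oc2cc(C)ccc21 | intermediate
12 | norcaradiene valence isomer of 13 (cyclopropane C1–C5–C10 on the arene face of C3, C1 methyl cis to O4) | C[C@@]12C(=O)C[C@]3(C(C)C)O[Si](C(C)(C)C)(C(C)(C)C)OC4=CC(C)=C[C@H]1[C@]243 | intermediate
13 | (1R,4R)-4,6-O-(di-tert-butylsilanediyl)-4,6-dihydroxydauca-5,7,9-trien-2-one (8a-methylazulenone) | C[C@@]12C=CC(C)=CC3=C1[C@](C(C)C)(CC2=O)O[Si](C(C)(C)C)(C(C)(C)C)O3 | intermediate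
14 | (1R,2R,4R)-4,6-O-(di-tert-butylsilanediyl)dauca-5,7,9-triene-2,4,6-triol | C[C@@]12C=CC(C)=CC3=C1[C@](C(C)C)(C[C@H]2O)O[Si](C(C)(C)C)(C(C)(C)C)O3 | intermediate
15 | (1R,2R,4R)-4,6-O-(di-tert-butylsilanediyl)-4,6-dihydroxydauca-5,7,9-trien-2-yl acetate | C[C@@]12C=CC(C)=CC3=C1[C@](C(C)C)(C[C@H]2OC(C)=O)O[Si](C(C)(C)C)(C(C)(C)C)O3 | intermediate
16 | (1R,2R,4R,5R)-4-hydroxy-6-oxodauca-7,9-dien-2-yl acetate (trans-fused) | O=C1C=C(C)C=C[C@]2(C)[C@@H]1[C@](O)(C(C)C)C[C@H]2OC(C)=O | intermediate
17 | (1R,2R,4R,5R,9R,10S)-9,10-epoxy-4-hydroxy-6-oxodauc-7-en-2-yl acetate (α-epoxide) | O=C1C=C(C)[C@H]3O[C@H]3[C@]2(C)[C@@H]1[C@](O)(C(C)C)C[C@H]2OC(C)=O | intermediate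
18 | (1S,2R,4R,5R,10R)-4,10-dihydroxy-6-oxodauc-8-en-2-yl acetate (10α-OH) | O=C1CC(C)=C[C@@H](O)[C@]2(C)[C@@H]1[C@](O)(C(C)C)C[C@H]2OC(C)=O | intermediate
19 | (1S,2R,4R,5S,6S,10R)-4,6,10-trihydroxydauc-8-en-2-yl acetate (6α-OH, 10α-OH) | O[C@H]1CC(C)=C[C@@H](O)[C@]2(C)[C@@H]1[C@](O)(C(C)C)C[C@H]2OC(C)=O | intermediate
20 | (1R,2R,4R,5S,6S)-4,6-dihydroxy-10-oxodauc-8-en-2-yl acetate | O[C@H]1CC(C)=CC(=O)[C@]2(C)[C@@H]1[C@](O)(C(C)C)C[C@H]2OC(C)=O | intermediate
21 | 4-methoxybenzoyl chloride | COc1ccc(C(Cl)=O)cc1 | starting material
22 | (1R,2R,4R,5S,6S)-2-acetoxy-4-hydroxy-10-oxodauc-8-en-6-yl 4-methoxybenzoate | COc1ccc(C(=O)O[C@H]2CC(C)=CC(=O)[C@]3(C)[C@@H]2[C@](O)(C(C)C)C[C@H]3OC(C)=O)cc1 | intermediate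
23 | (1S,2R,4R,5S,6S,10S)-2-acetoxy-4,10-dihydroxydauc-8-en-6-yl 4-methoxybenzoate (10β-OH) | COc1ccc(C(=O)O[C@H]2CC(C)=C[C@H](O)[C@]3(C)[C@@H]2[C@](O)(C(C)C)C[C@H]3OC(C)=O)cc1 | intermediate
24 | (1S,2R,4R,5S,6S,8R,9S,10R)-2-acetoxy-8,9-epoxy-4,10-dihydroxydaucan-6-yl 4-methoxybenzoate | COc1ccc(C(=O)O[C@H]2C[C@@]3(C)O[C@H]3[C@H](O)[C@]3(C)[C@@H]2[C@](O)(C(C)C)C[C@H]3OC(C)=O)cc1 | target

## Step count and least certain steps

Total step count: 15. Longest linear sequence: 15 (the route is linear from 1).

Step 6 (key step). Most likely failure: the tert-butyl groups of the silicon bridge crowd the tether and slow the cycloaddition, so that carbene dimerisation, 1,2-hydride shift to the enone or insertion into the isopropyl C–H bond takes over. Fallback (from 6, back at 16): the two oxygens are protected separately and the face is left to a chiral catalyst.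
- Methylation of the phenol (MeI, K2CO3, acetone) gives (3R)-3-(2-methoxy-4-methylphenyl)-2-methylhex-5-en-3-ol F1.
- Silylation (Et3SiOTf, 2,6-lutidine) gives triethyl{[(3R)-3-(2-methoxy-4-methylphenyl)-2-methylhex-5-en-3-yl]oxy}silane F2.
- Ozonolysis and chlorite oxidation as in step 4 give (3R)-3-(2-methoxy-4-methylphenyl)-4-methyl-3-(triethylsilyloxy)pentanoic acid F3.
- Activation and diazoethane as in step 5 give (5R)-2-diazo-5-(2-methoxy-4-methylphenyl)-6-methyl-5-(triethylsilyloxy)heptan-3-one F4.
- Cu(MeCN)4PF6 with the bis(oxazoline) antipode that matches C4 gives (1R,4R)-6-methoxy-4-(triethylsilyloxy)dauca-5,7,9-trien-2-one F5.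
- Reduction and acetylation as in steps 7 and 8 give (1R,2R,4R)-6-methoxy-4-(triethylsilyloxy)dauca-5,7,9-trien-2-ol F6 and (1R,2R,4R)-6-methoxy-4-(triethylsilyloxy)dauca-5,7,9-trien-2-yl acetate F7.
- Dilute aqueous oxalic acid hydrolyses the enol ether to (1R,2R,4R,5R)-6-oxo-4-(triethylsilyloxy)dauca-7,9-dien-2-yl acetate F8, and HF·pyridine then gives 16.

Step 2. Most likely failure: insufficient enantioselectivity, because the isopropyl group and the substituted aryl ring compete for the same place in the transition state. Fallback (from 4, back at 7): resolution instead of asymmetric induction.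
- Allylmagnesium bromide (2.5 equiv) gives racemic material, that is 6 together with 2-[(3S)-3-hydroxy-2-methylhex-5-en-3-yl]-5-methylphenol F9.
- Silylene formation as in step 3 gives 7 together with (4S)-2,2-di-tert-butyl-7-methyl-4-(propan-2-yl)-4-(prop-2-en-1-yl)-4H-1,3,2-benzodioxasiline F10.
- Preparative chromatography on a chiral stationary phase returns 7, at the cost of half the material.

Step 9. Most likely failure: protonation at C5 from the methyl face (cis fusion), or loss of the tertiary C4 hydroxyl once it is free next to the new ketone. Fallback (from 15, back at 16): C4 stays protected while C5 is set.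
- Aqueous oxalic acid in THF cleaves only the enol Si–O bond and gives (1R,2R,4R,5R)-4-[di-tert-butyl(hydroxy)silyloxy]-6-oxodauca-7,9-dien-2-yl acetate F11, possibly with its C5 epimer (1R,2R,4R,5S)-4-[di-tert-butyl(hydroxy)silyloxy]-6-oxodauca-7,9-dien-2-yl acetate F12.
- A catalytic amidine base equilibrates the mixture to the trans-fused F11 without risk of retro-aldol cleavage, and HF·pyridine then gives 16.

Step 11. Most likely failure: protonation of the C6 organosamarium from the open α face, giving the axial 6β-alcohol, or migration of the C8=C9 alkene into conjugation under the basic samarium alkoxides before the ketone is reduced. Fallback (from 17, back at 22): kinetic hydride reduction followed by inversion, with 18 isolated.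
- The first stage alone (SmI2, 2.2 equiv, −78 °C) gives 18, which is isolated.
- NaBH4 attacks from the open α face and gives (1S,2R,4R,5S,6R,10R)-4,6,10-trihydroxydauc-8-en-2-yl acetate F13.
- MnO2 gives (1R,2R,4R,5S,6R)-4,6-dihydroxy-10-oxodauc-8-en-2-yl acetate F14.
- A Mitsunobu reaction with 4-methoxybenzoic acid (PPh3, diisopropyl azodicarboxylate) installs the ester with inversion and gives 22. Elimination towards C7 is the risk of this fallback.

Step 15. Most likely failure: delivery of the oxidant by the C10 hydroxyl to the β face, giving the syn epoxy alcohol. Fallback (from 23, back at 24): the hydroxyl is masked so that it blocks instead of directing.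
- Et3SiOTf and 2,6-lutidine at −78 °C give (1R,2R,4R,5S,6S,10S)-2-acetoxy-4-hydroxy-10-(triethylsilyloxy)dauc-8-en-6-yl 4-methoxybenzoate F15.
- Buffered 3-chloroperbenzoic acid gives (1R,2R,4R,5S,6S,8R,9S,10R)-2-acetoxy-8,9-epoxy-4-hydroxy-10-(triethylsilyloxy)daucan-6-yl 4-methoxybenzoate F16.
- Bu4NF buffered with acetic acid at 0 °C gives 24.

## Further compounds

F1 | step 6 | (3R)-3-(2-methoxy-4-methylphenyl)-2-methylhex-5-en-3-ol | C=CC[C@@](O)(C(C)C)c1ccc(C)cc1OC
F2 | step 6 | triethyl{[(3R)-3-(2-methoxy-4-methylphenyl)-2-methylhex-5-en-3-yl]oxy}silane | C=CC[C@@](O[Si](CC)(CC)CC)(C(C)C)c1ccc(C)cc1OC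
F3 | step 6 | (3R)-3-(2-methoxy-4-methylphenyl)-4-methyl-3-(triethylsilyloxy)pentanoic acid | OC(=O)C[C@@](O[Si](CC)(CC)CC)(C(C)C)c1ccc(C)cc1OC
F4 | step 6 | (5R)-2-diazo-5-(2-methoxy-4-methylphenyl)-6-methyl-5-(triethylsilyloxy)heptan-3-one | CC(=[N+]=[N-])C(=O)C[C@@](O[Si](CC)(CC)CC)(C(C)C)c1ccc(C)cc1OC
F5 | step 6 | (1R,4R)-6-methoxy-4-(triethylsilyloxy)dauca-5,7,9-trien-2-one | C[C@@]12C=CC(C)=CC(OC)=C1[C@](O[Si](CC)(CC)CC)(C(C)C)CC2=O
F6 | step 6 | (1R,2R,4R)-6-methoxy-4-(triethylsilyloxy)dauca-5,7,9-trien-2-ol | C[C@@]12C=CC(C)=CC(OC)=C1[C@](O[Si](CC)(CC)CC)(C(C)C)C[C@H]2O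
F7 | step 6 | (1R,2R,4R)-6-methoxy-4-(triethylsilyloxy)dauca-5,7,9-trien-2-yl acetate | C[C@@]12C=CC(C)=CC(OC)=C1[C@](O[Si](CC)(CC)CC)(C(C)C)C[C@H]2OC(C)=O
F8 | step 6 | (1R,2R,4R,5R)-6-oxo-4-(triethylsilyloxy)dauca-7,9-dien-2-yl acetate | O=C1C=C(C)C=C[C@]2(C)[C@@H]1[C@](O[Si](CC)(CC)CC)(C(C)C)C[C@H]2OC(C)=O
F9 | step 2 | 2-[(3S)-3-hydroxy-2-methylhex-5-en-3-yl]-5-methylphenol | C=CC[C@](O)(C(C)C)c1ccc(C)cc1O
F10 | step 2 | (4S)-2,2-di-tert-butyl-7-methyl-4-(propan-2-yl)-4-(prop-2-en-1-yl)-4H-1,3,2-benzodioxasiline | C=CC[C@@]1(C(C)C)O[Si](C(C)(C)C)(C(C)(C)C)Oc2cc(C)ccc21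
F11 | step 9 | (1R,2R,4R,5R)-4-[di-tert-butyl(hydroxy)silyloxy]-6-oxodauca-7,9-dien-2-yl acetate | O=C1C=C(C)C=C[C@]2(C)[C@@H]1[C@](O[Si](O)(C(C)(C)C)C(C)(C)C)(C(C)C)C[C@H]2OC(C)=O
F12 | step 9 | (1R,2R,4R,5S)-4-[di-tert-butyl(hydroxy)silyloxy]-6-oxodauca-7,9-dien-2-yl acetate | O=C1C=C(C)C=C[C@]2(C)[C@H]1[C@](O[Si](O)(C(C)(C)C)C(C)(C)C)(C(C)C)C[C@H]2OC(C)=O
F13 | step 11 | (1S,2R,4R,5S,6R,10R)-4,6,10-trihydroxydauc-8-en-2-yl acetate | O[C@@H]1CC(C)=C[C@@H](O)[C@]2(C)[C@@H]1[C@](O)(C(C)C)C[C@H]2OC(C)=O
F14 | step 11 | (1R,2R,4R,5S,6R)-4,6-dihydroxy-10-oxodauc-8-en-2-yl acetate | O[C@@H]1CC(C)=CC(=O)[C@]2(C)[C@@H]1[C@](O)(C(C)C)C[C@H]2OC(C)=O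
F15 | step 15 | (1R,2R,4R,5S,6S,10S)-2-acetoxy-4-hydroxy-10-(triethylsilyloxy)dauc-8-en-6-yl 4-methoxybenzoate | COc1ccc(C(=O)O[C@H]2CC(C)=C[C@H](O[Si](CC)(CC)CC)[C@]3(C)[C@@H]2[C@](O)(C(C)C)C[C@H]3OC(C)=O)cc1
F16 | step 15 | (1R,2R,4R,5S,6S,8R,9S,10R)-2-acetoxy-8,9-epoxy-4-hydroxy-10-(triethylsilyloxy)daucan-6-yl 4-methoxybenzoate | COc1ccc(C(=O)O[C@H]2C[C@@]3(C)O[C@H]3[C@H](O[Si](CC)(CC)CC)[C@]3(C)[C@@H]2[C@](O)(C(C)C)C[C@H]3OC(C)=O)cc1
A1 | alternative 1 | (7aR)-7a-methyl-2,3,7,7a-tetrahydro-1H-indene-1,5(6H)-dione (Hajos–Parrish ketone, R antipode) | C[C@@]12CCC(=O)C=C1CCC2=O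
A2 | alternative 1 | tert-butyl{[(1R,7aR)-7a-methyl-5-(trimethylsilyloxy)-2,6,7,7a-tetrahydro-1H-inden-1-yl]oxy}dimethylsilane (silyl dienol ether) | C[C@@]12CCC(O[Si](C)(C)C)=CC1=CC[C@H]2O[Si](C)(C)C(C)(C)C
A3 | alternative 1 | hydroazulene dienone (C8 ketone, C6=C7, C4=C5, C2 tert-butyldimethylsilyl ether cis to the C1 methyl) | C[C@@]12CCC(=O)C=CC1=CC[C@H]2O[Si](C)(C)C(C)(C)C
A4 | alternative 2 | 3-diazo-4-(triethylsilyloxy)-3,4-secodauc-7-ene-2,6-dione (diazoketone on C1, silylated carbinol side chain on C5) | O=C1C=C(C)CC[C@@](C)(C(=O)C=[N+]=[N-])[C@@H]1[C@H](O[Si](CC)(CC)CC)C(C)C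
A5 | alternative 2 | trans-fused 4-(triethylsilyloxy)dauc-7-ene-2,6-dione | O=C1C=C(C)CC[C@]2(C)[C@@H]1[C@](O[Si](CC)(CC)CC)(C(C)C)CC2=O
A6 | alternative 3 | 1,2-epoxy-10-(4-methoxybenzyloxy)-4-(triethylsilyloxy)-1,10-secodauca-7,9-dien-6-one (7Z,9E) | O=C(/C=C(C)\C=C\OCc1ccc(OC)cc1)[C@H]1[C@](O[Si](CC)(CC)CC)(C(C)C)C[C@H]2O[C@@]12C
A7 | alternative 3 | trans-fused 2-hydroxy-10-(4-methoxybenzyloxy)-4-(triethylsilyloxy)dauc-8-en-6-one | O=C1CC(C)=C[C@H](OCc3ccc(OC)cc3)[C@]2(C)[C@@H]1[C@](O[Si](CC)(CC)CC)(C(C)C)C[C@H]2O
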